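Ring A carbons are cited by their chroman-4-one locants: C8 (quaternary, carrying prenyl and the lavandulyl CH2), C7 (ketone), C6 (carrying the CH(Ph)CH2CO2H arm), C5 (enol) and the two carbons shared with ring B.
Retrosynthetic cuts: the C=CH2 and C–CH3 bonds of the isopropenyl group (back to a lactone carbonyl held on the C7 oxygen), then the C8–CH2 bond of the lavandulyl unit, the C7–O acyl bond, the C8–prenyl bond, the ester of the arm (back to a dihydrocoumarin on the C5 oxygen), the benzylic C–Ph bond, the O–CH bond of ring B, the aryl–acyl bond and the coumarin ring.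
Forward order: coumarin ring on phloroglucinol, acylation, ring B, phenyl group, lactone opening, prenyl at C8, acrylate on the C7 oxygen, then closure of a delta-lactone with dearomatisation of ring A, and conversion of the lactone carbonyl into the isopropenyl group.
Enabling feature: C8 lies para to the C5 oxygen and next to the C7 oxygen, and C8, the CH2 and CH of the lavandulyl group, its isopropenyl carbon, the C7 oxygen and C7 can be drawn as a six-membered lactone, so a 2-prenylacrylate on the C7 oxygen can hand its CH2 to C8.
Stereochemistry: ring B (2R,3S) from a quinine-catalysed oxa-Michael closure; the benzylic centre (S) from a Rh(acac)(C2H4)2/(S)-SEGPHOS-catalysed conjugate arylation; C8 (S) from the face of the dearomatising addition; the lavandulyl CH (S) by equilibration to the trans lactone.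

Key step: step 10

Assumption: the enolised tricarbonyl of ring A is written as the tautomer of the target SMILES (C7 ketone, C5 enol), and the sense of induction of quinine and of (S)-SEGPHOS is taken from the closest coumarin analogues, the pseudo-enantiomeric catalyst being used if the opposite sense is found.

**Route**

Step 1
Reactants: 1 phloroglucinol; 2 ethyl propiolate
Product: 3 5,7-dihydroxycoumarin
Conditions: ZnCl2, neat, 90 °C
Reagents that add atoms: none
Why: Pechmann-type condensation in which the arene adds through carbon to the propiolate and the neighbouring hydroxyl lactonises; the threefold symmetry of 1 allows only one coumarin.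

Step 2
Reactants: 3 5,7-dihydroxycoumarin; 4 tigloyl chloride
Product: 5 5,7-dihydroxy-8-[(E)-2-methylbut-2-enoyl]coumarin
Conditions: AlCl3, PhNO2/1,2-dichloroethane, rt
Reagents that add atoms: none
Why: Friedel–Crafts acylation, which in 5,7-dihydroxycoumarins is known to prefer coumarin position 8 (ortho to the 7-hydroxyl, para to the 5-hydroxyl) over position 6, complexation of the phenolic oxygens by AlCl3 keeping the enone open until work-up.

Step 3
Reactants: 5 5,7-dihydroxy-8-[(E)-2-methylbut-2-enoyl]coumarin
Product: 6 (8R,9S)-5-hydroxy-8,9-dimethyl-8,9-dihydro-2H,10H-pyrano[2,3-f]chromene-2,10-dione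
Conditions: (−)-quinine (20 mol %), chlorobenzene, rt
Reagents that add atoms: none
Why: quinine-catalysed intramolecular oxa-Michael addition of the 7-hydroxyl (the only hydroxyl ortho to the acyl group) to the tigloyl enone, the alkaloid acting as chiral general base to set the O–CH centre and kinetic protonation of the enol giving the cis-dimethyl relationship, as known for 7-hydroxy-8-tigloylcoumarins.

Step 4
Reactants: 6 cis-dimethylchromanone-fused coumarin; 7 phenylboronic acid
Product: 8 (4S,8R,9S)-5-hydroxy-8,9-dimethyl-4-phenyl-3,4,8,9-tetrahydro-2H,10H-pyrano[2,3-f]chromene-2,10-dione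
Conditions: Rh(acac)(C2H4)2 (3 mol %), (S)-SEGPHOS, dioxane/H2O 10:1, 60 °C
Reagents that add atoms: none
Why: Hayashi–Miyaura asymmetric conjugate addition of an arylboronic acid to a coumarin, in which the (S)-SEGPHOS complex of monovalent rhodium should select the face that gives 4S irrespective of the remote ring B centres, while the aryl ketone and the phenol stay inert.

Step 5
Reactants: 8 4-phenyl dihydrocoumarin
Product: 9 methyl (3S)-3-[(2R,3S)-5,7-dihydroxy-2,3-dimethyl-4-oxochroman-6-yl]-3-phenylpropanoate
Conditions: K2CO3 (0.2 equiv), MeOH, 0 °C; AcOH quench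
Reagents that add atoms: methanol, CO
Why: base-catalysed transesterification of the aryl lactone frees the phenol next to the ring B carbonyl (the hydrogen-bonded C5 hydroxyl) and turns the arm into its methyl ester; cold, brief conditions should spare the epimerisable cis centre, and the hydroxy ester is kept neutral and used at once so that it does not close again.

Step 6
Reactants: 9 dihydroxychromanone ester; 10 prenyl bromide
Product: 11 methyl (3S)-3-[(2R,3S)-5,7-dihydroxy-2,3-dimethyl-8-(3-methylbut-2-en-1-yl)-4-oxochroman-6-yl]-3-phenylpropanoate
Conditions: DBU, THF, 0 °C → rt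
Reagents that add atoms: none
Why: C-alkylation of a phloroglucinol-type phenoxide by an allylic bromide at C8, the only unsubstituted ring carbon and ortho/para to the two phenolic oxygens, with O-prenylation the expected minor competitor.

Step 7
Reactants: 12 ethyl 2-(bromomethyl)acrylate; 13 2-methylprop-1-enylmagnesium bromide
Product: 14 ethyl 5-methyl-2-methylidenehex-4-enoate
Conditions: CuI (10 mol %), THF, −78 → 0 °C
Reagents that add atoms: none
Why: CuI-catalysed allylic substitution (SN2') of the bromomethyl acrylate by the alkenyl Grignard reagent, direct and allylic displacement leading to the same 2-prenylacrylate.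

Step 8
Reactants: 14 ethyl 2-prenylacrylate
Product: 15 5-methyl-2-methylidenehex-4-enoic acid
Conditions: LiOH, THF/H2O, rt; then 1 M HCl
Reagents that add atoms: lithium hydroxide, [Li+].[OH-]
Why: ester saponification, the alpha-substituted acrylate being a poor acceptor for hydroxide.

Step 9
Reactants: 11 8-prenyl dihydroxychromanone ester; 15 2-prenylacrylic acid
Product: 16 (2R,3S)-5-hydroxy-6-[(1S)-3-methoxy-3-oxo-1-phenylpropyl]-2,3-dimethyl-8-(3-methylbut-2-en-1-yl)-4-oxochroman-7-yl 5-methyl-2-methylidenehex-4-enoate
Conditions: N,N'-diisopropylcarbodiimide, DMAP (cat.), CH2Cl2, 0 °C → rt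
Reagents that add atoms: none
Why: Steglich-type carbodiimide esterification, selective for the C7 hydroxyl (the acidic, non-chelated phenol) because the C5 hydroxyl is locked in a hydrogen bond to the ring B carbonyl.

Step 10
Reactants: 16 aromatic 8-prenyl chromanone 7-O-(2-prenylacrylate)
Product: 18 dearomatised trans enol lactone, via cis lactone 17 (not isolated)
Conditions: Cs2CO3 (0.5 equiv), N-(9-anthracenylmethyl)cinchoninium or -cinchonidinium bromide (10 mol %, the matched pseudo-enantiomer), 4 Å MS, toluene, −20 °C → rt
Reagents that add atoms: none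
Why: Proposed new method: carbonate removes the proton of the chelated C5 hydroxyl and the phenoxide, paired with the chiral ammonium ion, attacks through its para carbon C8 the beta-carbon of the acrylate held on the C7 oxygen, after which the ester enolate is protonated by unreacted phenol, leaving ring A as a cross-conjugated dienone that keeps two vinylogous acyl conjugations, so the modest loss of aromaticity of this phloroglucinol ring should be outweighed by the new C–C bond. The closest known reactions are the base-mediated dearomative conjugate additions and SN2' alkylations of acylphloroglucinols and the hydroarylation of aryl acrylates to dihydrocoumarins. The delta-lactone closes in the 6-endo-trig mode, the same mode by which aryl acrylates give dihydrocoumarins. The C8 centre is fixed by the face on which the C8–CH2 bond forms: the ester plane is perpendicular to ring A and should lie anti to the phenyl group of the neighbouring C6 benzylic centre, and the cinchona ammonium counter-ion is chosen to reinforce that face. The alpha-carbon is set under thermodynamic control, because the C8 prenyl group is pseudo-axial on the lactone and enolisation therefore funnels the cis epimer 17 into 18, whose side chain is pseudo-equatorial and trans. The step needs attack at C8 and not at C6, which the secondary benzylic arm on C6 and the reversibility of the addition should secure, and it needs a non-nucleophilic base so that the acyl-transfer-active enol lactone survives.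

Step 11
Reactants: 18 trans enol lactone
Product: 19 N-methoxy-N-methyl amide of the ring-opened acid (ring A as enolised tricarbonyl; C8 S; side-chain centre S)
Conditions: MeNHOMe·HCl, pyridine, CH2Cl2, 0 °C → rt
Reagents that add atoms: N,O-dimethylhydroxylamine hydrochloride, CNOC.Cl
Why: aminolysis of an enol lactone, which is a vinylogous anhydride and therefore transfers its acyl group to the free amine without a metal promoter, leaving the methyl ester untouched and the side-chain centre no longer next to an activated acyl group.

Step 12
Reactants: 19 Weinreb amide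
Product: 20 methyl ketone (CH3C(=O)–CH(prenyl)–CH2– on C8)
Conditions: MeMgBr (3 equiv), THF, −40 → 0 °C; aq. NH4Cl
Reagents that add atoms: methylmagnesium bromide, C[Mg]Br
Why: Weinreb ketone synthesis, in which the first equivalent turns the tricarbonyl into its bromomagnesium enolate (shielding the ring carbonyls), the chelated tetrahedral adduct prevents over-addition and the low temperature should spare the methyl ester.

Step 13
Reactants: 20 methyl ketone
Product: 21 methyl ester of the target
Conditions: Zn, CH2Br2, TiCl4, THF; then 20, CH2Cl2, 0 °C → rt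
Reagents that add atoms: dibromomethane, BrCBr
Why: Takai–Lombardo methylenation, in which the non-basic CH2(ZnBr)2/TiCl4 reagent converts the ketone into the isopropenyl group without epimerising the adjacent centre and without attacking the ester.

Step 14
Reactants: 21 methyl ester of the target
Product: 22 CNP0150579.2
Conditions: LiOH, THF/H2O, 0 °C → rt; then 1 M HCl to pH 3
Reagents that add atoms: lithium hydroxide, [Li+].[OH-]
Why: ester saponification, during which the tricarbonyl is present as its enolate and thereby protects ring A against retro-Claisen cleavage and the cis centre of ring B against epimerisation.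

**Compound list**

1 | phloroglucinol | Oc1cc(O)cc(O)c1 | starting material
2 | ethyl propiolate | C#CC(=O)OCC | starting material
3 | 5,7-dihydroxycoumarin | O=C1C=Cc2c(O)cc(O)cc2O1 | intermediate
4 | tigloyl chloride, (E)-2-methylbut-2-enoyl chloride | C/C=C(\C)C(Cl)=O | starting material
5 | 5,7-dihydroxy-8-[(E)-2-methylbut-2-enoyl]-2H-chromen-2-one | C/C=C(\C)C(=O)c1c(O)cc(O)c2C=CC(=O)Oc12 | intermediate
6 | (8R,9S)-5-hydroxy-8,9-dimethyl-8,9-dihydro-2H,10H-pyrano[2,3-f]chromene-2,10-dione (coumarin with a cis-2,3-dimethylchroman-4-one ring fused through the 7-oxygen and position 8) | O=C1C=Cc2c(O)cc3O[C@H](C)[C@H](C)C(=O)c3c2O1 | intermediate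
7 | phenylboronic acid | OB(O)c1ccccc1 | starting material
8 | (4S,8R,9S)-5-hydroxy-8,9-dimethyl-4-phenyl-3,4,8,9-tetrahydro-2H,10H-pyrano[2,3-f]chromene-2,10-dione | O=C1C[C@@H](c4ccccc4)c2c(O)cc3O[C@H](C)[C@H](C)C(=O)c3c2O1 | intermediate
9 | methyl (3S)-3-[(2R,3S)-5,7-dihydroxy-2,3-dimethyl-4-oxochroman-6-yl]-3-phenylpropanoate | COC(=O)C[C@@H](c1ccccc1)c1c(O)cc2O[C@H](C)[C@H](C)C(=O)c2c1O | intermediate
10 | prenyl bromide, 1-bromo-3-methylbut-2-ene | CC(C)=CCBr | starting material
11 | methyl (3S)-3-[(2R,3S)-5,7-dihydroxy-2,3-dimethyl-8-(3-methylbut-2-en-1-yl)-4-oxochroman-6-yl]-3-phenylpropanoate | COC(=O)C[C@@H](c1ccccc1)c1c(O)c(CC=C(C)C)c2O[C@H](C)[C@H](C)C(=O)c2c1O | intermediate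
12 | ethyl 2-(bromomethyl)acrylate | C=C(CBr)C(=O)OCC | starting material
13 | 2-methylprop-1-enylmagnesium bromide | CC(C)=C[Mg]Br | starting material
14 | ethyl 5-methyl-2-methylidenehex-4-enoate | C=C(CC=C(C)C)C(=O)OCC | intermediate
15 | 5-methyl-2-methylidenehex-4-enoic acid (2-prenylacrylic acid) | C=C(CC=C(C)C)C(=O)O | intermediate
16 | (2R,3S)-5-hydroxy-6-[(1S)-3-methoxy-3-oxo-1-phenylpropyl]-2,3-dimethyl-8-(3-methylbut-2-en-1-yl)-4-oxochroman-7-yl 5-methyl-2-methylidenehex-4-enoate (key-step precursor) | COC(=O)C[C@@H](c1ccccc1)c1c(OC(=O)C(=C)CC=C(C)C)c(CC=C(C)C)c2O[C@H](C)[C@H](C)C(=O)c2c1O | intermediate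
17 | cis enol lactone: as 18 but with the lactone alpha-carbon R, its prenyl group cis to the C8 prenyl group | O=C3[C@H](CC=C(C)C)C[C@]1(CC=C(C)C)C(O3)=C([C@@H](CC(=O)OC)c4ccccc4)C(=O)C2=C1O[C@H](C)[C@H](C)C2=O | intermediate
18 | trans enol lactone (key-step product): delta-lactone O–C(=O)–CH(prenyl)–CH2 bridging the C7 oxygen and C8; C8 (S) bears prenyl; lactone alpha-carbon (S) with prenyl trans to the C8 prenyl; C5 ketone; double bond between the two ring-fusion carbons; ring B (2R,3S); C6 bears the (S)-CH(Ph)CH2CO2Me arm | O=C3[C@@H](CC=C(C)C)C[C@]1(CC=C(C)C)C(O3)=C([C@@H](CC(=O)OC)c4ccccc4)C(=O)C2=C1O[C@H](C)[C@H](C)C2=O | intermediate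
19 | Weinreb amide: ring A enolised tricarbonyl with C8 (S) bearing prenyl and CH2–CH(prenyl)–C(=O)N(OMe)Me, side-chain centre S, arm as methyl ester | CON(C)C(=O)[C@@H](CC=C(C)C)C[C@]1(CC=C(C)C)C(=O)C([C@@H](CC(=O)OC)c2ccccc2)=C(O)C2=C1O[C@H](C)[C@H](C)C2=O | intermediate
20 | methyl ketone: as 19 with C(=O)CH3 in place of the amide | CC(=O)[C@@H](CC=C(C)C)C[C@]1(CC=C(C)C)C(=O)C([C@@H](CC(=O)OC)c2ccccc2)=C(O)C2=C1O[C@H](C)[C@H](C)C2=O | intermediate
21 | methyl ester of CNP0150579.2 | C=C(C)[C@@H](CC=C(C)C)C[C@]1(CC=C(C)C)C(=O)C([C@@H](CC(=O)OC)c2ccccc2)=C(O)C2=C1O[C@H](C)[C@H](C)C2=O | intermediate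
22 | CNP0150579.2 | C=C(C)[C@@H](CC=C(C)C)C[C@]1(CC=C(C)C)C(=O)C([C@@H](CC(=O)O)c2ccccc2)=C(O)C2=C1O[C@H](C)[C@H](C)C2=O | target

**Step count**

Total: 14 steps. Longest linear sequence: 12 steps (steps 1–6 and 9–14); steps 7 and 8 make the acrylic acid fragment.

**Steps most likely to fail**

Step 10. The equilibrium between the aromatic ester and the dearomatised lactone may not lie far enough on the lactone side, the two faces of C8 may be poorly discriminated, or the base may transfer the acyl group instead of triggering the addition. Within the same disconnection, the unwanted C8 epimer can be returned to 16 by base-induced retro-addition and recycled, and N,O-dimethylhydroxylamine can be added to the same pot so that aminolysis of the enol lactone drains an unfavourable equilibrium. The fallback uses known reaction types, sets out from 9 and returns at 21. Iodination of 9 with N-iodosuccinimide at the only free ring carbon should give the 8-iodo chromanone F1. Commercial (R)-lavandulol is converted with I2, PPh3 and imidazole into (R)-lavandulyl iodide F2 and then with Zn dust and LiCl into (R)-lavandulylzinc iodide F3. Negishi coupling of F1 with an excess of F3 (Pd(OAc)2, SPhos, THF; the excess covers the two phenolic protons) should give the aromatic 8-lavandulyl chromanone F4, whose side-chain centre comes from the chiral pool. Dearomative C-prenylation of F4 with 10 and LiN(SiMe3)2 in THF at 0 °C, the standard access to geminally dialkylated acylphloroglucinols, would then give 21 together with its C8 epimer, which has to be separated.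

Step 4. Insertion of the electron-rich coumarin, hindered by the peri hydroxyl, into the aryl–rhodium bond may be slower than protodeboronation, or catalyst control over the new centre may be incomplete. The fallback carries the phenyl group from the start and sets the centre by hydride delivery; it sets out from 1 and returns at 8. Pechmann condensation of 1 with ethyl benzoylacetate in CF3CO2H gives 5,7-dihydroxy-4-phenylcoumarin F5. Friedel–Crafts acylation with 4 and AlCl3 gives the 8-tigloyl coumarin F6. The quinine-catalysed oxa-Michael closure of step 3 gives the cis-dimethylchromanone-fused 4-phenylcoumarin F7. Asymmetric conjugate reduction of F7 with CuH generated from Cu(OAc)2 and polymethylhydrosiloxane (the DTBM-SEGPHOS enantiomer that delivers 4S, t-BuOH, toluene, low temperature), a known reaction of 4-arylcoumarins that should spare the hindered vinylogous-ester ketone, then gives 8.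

Step 12. The Grignard reagent may attack the unhindered methyl ester of the arm in competition with the alpha-branched amide, or conversion may stall once the substrate is present as a poorly soluble bromomagnesium enolate. The fallback sets out from 18 and returns at 20. Thiolysis of the enol lactone with ethanethiol and Et3N in CH2Cl2 gives the S-ethyl thioester F8. Fukuyama coupling of F8 with MeZnI and PdCl2(PPh3)2 in toluene converts the thioester into the methyl ketone 20 under conditions that leave a methyl ester untouched.

Further compounds
F1 | step 10 | methyl (3S)-3-[(2R,3S)-5,7-dihydroxy-8-iodo-2,3-dimethyl-4-oxochroman-6-yl]-3-phenylpropanoate | COC(=O)C[C@@H](c1ccccc1)c1c(O)c(I)c2O[C@H](C)[C@H](C)C(=O)c2c1O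
F2 | step 10 | (R)-lavandulyl iodide, (3R)-3-(iodomethyl)-2,6-dimethylhepta-1,5-diene | C=C(C)[C@@H](CC=C(C)C)CI
F3 | step 10 | (R)-lavandulylzinc iodide | C=C(C)[C@@H](CC=C(C)C)C[Zn]I
F4 | step 10 | methyl (3S)-3-[(2R,3S)-5,7-dihydroxy-2,3-dimethyl-8-[(2S)-5-methyl-2-(prop-1-en-2-yl)hex-4-en-1-yl]-4-oxochroman-6-yl]-3-phenylpropanoate | COC(=O)C[C@@H](c1ccccc1)c1c(O)c(C[C@H](CC=C(C)C)C(C)=C)c2O[C@H](C)[C@H](C)C(=O)c2c1O
F5 | step 4 | 5,7-dihydroxy-4-phenylcoumarin | O=C1C=C(c2ccccc2)c2c(O)cc(O)cc2O1
F6 | step 4 | 5,7-dihydroxy-8-[(E)-2-methylbut-2-enoyl]-4-phenylcoumarin | C/C=C(\C)C(=O)c1c(O)cc(O)c2C(c3ccccc3)=CC(=O)Oc12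
F7 | step 4 | (8R,9S)-5-hydroxy-8,9-dimethyl-4-phenyl-8,9-dihydro-2H,10H-pyrano[2,3-f]chromene-2,10-dione | O=C1C=C(c4ccccc4)c2c(O)cc3O[C@H](C)[C@H](C)C(=O)c3c2O1
F8 | step 12 | S-ethyl thioester of the ring-opened acid (as 19 with C(=O)SEt in place of the amide) | CCSC(=O)[C@@H](CC=C(C)C)C[C@]1(CC=C(C)C)C(=O)C([C@@H](CC(=O)OC)c2ccccc2)=C(O)C2=C1O[C@H](C)[C@H](C)C2=O
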